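**Plan**

- Labdane numbering (C1–C20) is used for the terpenoid part, also in the monocyclic precursors. The retrosynthesis cuts first the ester bond between C15 and glycerol O2, then C9–C10 (ring B), then the C8=C9 alkene.
- Forward: ring A is bought as the ring of (R)-α-ionone (its butenone chain becomes C6–C7–C8 with C17). The C9, C11–C16 chain comes from ozonised (R)-citronellic acid and is joined at C8=C9 by a Wittig reaction. Acid then closes ring B, and the glycerol ester is made last.
- Enabling feature: in diene acid 10 the ring-A alkene C1=C10 sits next to the stereogenic C5–H, and the trisubstituted C8=C9 alkene hangs from C5 through C6–C7. A cation at C10 therefore finds C9 in reach for a six-membered closure.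
- Stereochemistry: C5 comes from (R)-α-ionone and C10 is induced by C5 during ring closure. C13 comes from (R)-citronellic acid. Glycerol C2 comes from (S)-solketal, whose ring CH2O arm becomes the acetate arm and whose free CH2OH arm ends as the free hydroxyl.

Key step: step 6

Assumption: (R)-α-ionone, (R)-citronellic acid and (S)-solketal are bought in high enantiomeric purity; the optical purity of 1 and 4 fixes the diastereomeric purity of the ring system relative to C13.

**Route**

Step 1
Reactants: 1 (R)-α-ionone
Product: 3 (R)-dihydro-α-ionone, via triethylsilyl enol ether 2 (not isolated)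
Conditions: Et3SiH (1.1 equiv), RhCl(PPh3)3 (0.5 mol %), benzene, 50 °C; then K2CO3 (cat.), MeOH–H2O, rt
Reagents that add atoms: none
Why: Rhodium-catalysed 1,4-hydrosilylation of an enone with a monohydrosilane gives the silyl enol ether, which hydrolyses to the saturated ketone; the isolated trisubstituted ring alkene and the ring stereocentre are not touched.

Step 2
Reactants: 4 (R)-citronellic acid
Product: 6 (3R)-6-hydroxy-3-methylhexanoic acid, via ozonide 5 (not isolated)
Conditions: O3, CH2Cl2, −78 °C; then NaBH4 (excess), MeOH, −78 °C → rt; acidic work-up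
Reagents that add atoms: ozone, [O-][O+]=O
Why: Ozonolysis cleaves the only alkene and borohydride reduces the ozonide directly to the primary alcohol; the methyl-bearing centre is remote and unaffected.

Step 3
Reactants: 6 (3R)-6-hydroxy-3-methylhexanoic acid
Product: 7 (3R)-6-bromo-3-methylhexanoic acid
Conditions: 48% aq. HBr, conc. H2SO4 (cat.), 100 °C
Reagents that add atoms: hydrogen bromide, Br
Why: SN2 displacement of the protonated primary hydroxyl by bromide, the standard preparation of ω-bromoalkanoic acids from hydroxy acids; the C3 centre is not α to the carboxyl and cannot epimerise.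

Step 4
Reactants: 7 (3R)-6-bromo-3-methylhexanoic acid
Product: 8 [(4R)-5-carboxy-4-methylpentyl]triphenylphosphonium bromide
Conditions: PPh3, MeCN, reflux
Reagents that add atoms: triphenylphosphine, c1ccc(cc1)P(c1ccccc1)c1ccccc1
Why: SN2 quaternisation of triphenylphosphine by a primary bromide, as used for the common ω-carboxyalkylphosphonium salts.

Step 5
Reactants: 8 [(4R)-5-carboxy-4-methylpentyl]triphenylphosphonium bromide + 3 (R)-dihydro-α-ionone
Product: 10 (3R)-3,7-dimethyl-9-[(1R)-2,6,6-trimethylcyclohex-2-en-1-yl]non-6-enoic acid (E/Z mixture at C8=C9), via potassium ylide carboxylate 9 (not isolated)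
Conditions: 8 (1.5 equiv), KOtBu (3.0 equiv), THF, 0 °C → rt; then 3, rt → 50 °C; acidic work-up
Reagents that add atoms: none
Why: Wittig reaction of a methyl ketone with a non-stabilised carboxylate-bearing ylide (two equivalents of base per salt), the way homofarnesic-type acids are made from methyl ketones; the E/Z mixture is acceptable because both isomers converge in step 6, and acid–base extraction should separate 10 from Ph3PO.

Step 6
Reactants: 10 (3R)-3,7-dimethyl-9-[(1R)-2,6,6-trimethylcyclohex-2-en-1-yl]non-6-enoic acid (E/Z)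
Product: 15 (5R,10R,13R)-labd-8-en-15-oic acid, via C10 carbocation 11 (not isolated), via C8 carbocation 12 (not isolated), via labd-7-en-15-oic acid 13 (not isolated), via labd-8(17)-en-15-oic acid 14 (not isolated)
Conditions: FSO3H (5 equiv), 2-nitropropane, −78 °C; Et3N quench at −78 °C, acidic work-up; crude acids, 57% aq. HI (cat.), benzene, 80 °C
Reagents that add atoms: none
Why: FSO3H protonates C1 of the ring-A alkene (Markovnikov) to the tertiary C10 cation 11, C9 of the chain alkene bonds to C10 to give the tertiary C8 cation 12, and proton loss followed by HI-mediated re-protonation of the Δ7 and Δ8(17) acids 13 and 14 through 12 should drain the material to the tetrasubstituted C8=C9 alkene. The closest known reaction type is the superacid cation–olefin cyclisation of α-monocyclic, dihydro-α-ionone-derived terpenoid acids and esters to drimane and labdane bicycles, with HI in benzene as the usual way to move a labdane alkene to the 8(9) position. Ring B closes in the 6-endo-trig mode (both alkene carbons end up in the ring), the sense that pairs a six-membered ring with a tertiary cation at C8. The new C10 centre is controlled by the C5 centre from α-ionone: in the chair-like transition state the C4–C5 bond is equatorial on the forming ring, so the C10 methyl ends up anti to C5–H (trans-decalin). The step needs closure to outrun loss of the C5 proton from 11, which would move the ring alkene to the tetrasubstituted position and erase the controlling centre; the low temperature and the nucleophilic trisubstituted alkene held close by the C6–C7 tether should secure this, and no control of alkene geometry is needed because C8 and C9 are sp2 in 15. The carboxylic acid is only protonated at −78 °C and cannot trap C8, since that would require an eight-membered lactone.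

Step 7
Reactants: 16 (S)-solketal
Product: 17 (4R)-4-{[(tert-butyldiphenylsilyl)oxy]methyl}-2,2-dimethyl-1,3-dioxolane
Conditions: TBDPSCl, imidazole, CH2Cl2, 0 °C → rt
Reagents that add atoms: tert-butyl(chloro)diphenylsilane, CC(C)(C)[Si](Cl)(c1ccccc1)c1ccccc1
Why: Standard imidazole-promoted silylation of a primary alcohol; the descriptor changes to R only through the priority rules, no bond at the stereocentre is touched.

Step 8
Reactants: 17 (4R)-4-{[(tert-butyldiphenylsilyl)oxy]methyl}-2,2-dimethyl-1,3-dioxolane
Product: 18 (2R)-3-[(tert-butyldiphenylsilyl)oxy]propane-1,2-diol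
Conditions: AcOH–H2O (4:1), 40 °C
Reagents that add atoms: none
Why: Aqueous-acid hydrolysis of the isopropylidene acetal, to which a primary TBDPS ether is inert.

Step 9
Reactants: 18 (2R)-3-[(tert-butyldiphenylsilyl)oxy]propane-1,2-diol
Product: 19 (2R)-3-[(tert-butyldiphenylsilyl)oxy]-2-hydroxypropyl acetate
Conditions: AcCl (1.05 equiv), 2,4,6-collidine, CH2Cl2, −78 °C
Reagents that add atoms: acetyl chloride, CC(=O)Cl
Why: Kinetically selective acylation of the primary hydroxyl of a 1,2-diol with acetyl chloride and a hindered pyridine base at low temperature; the base is too weak to drive acyl or silyl migration.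

Step 10
Reactants: 15 (5R,10R,13R)-labd-8-en-15-oic acid + 19 (2R)-3-[(tert-butyldiphenylsilyl)oxy]-2-hydroxypropyl acetate
Product: 20 (2R)-1-acetoxy-3-[(tert-butyldiphenylsilyl)oxy]propan-2-yl (5R,10R,13R)-labd-8-en-15-oate
Conditions: DCC, DMAP (cat.), CH2Cl2, 0 °C → rt
Reagents that add atoms: none
Why: Steglich esterification of a secondary alcohol with an unhindered acid that has no α-stereocentre; low temperature and little DMAP should keep the neighbouring acetate in place.

Step 11
Reactants: 20 (2R)-1-acetoxy-3-[(tert-butyldiphenylsilyl)oxy]propan-2-yl (5R,10R,13R)-labd-8-en-15-oate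
Product: 21 (2S)-1-acetoxy-3-hydroxypropan-2-yl (5R,10R,13R)-labd-8-en-15-oate (target, CNP0216082.1)
Conditions: HF·pyridine, pyridine, THF, 0 °C → rt
Reagents that add atoms: none
Why: Fluoride cleavage of the Si–O bond under weakly acidic, pyridine-buffered conditions, which should suppress 1,2-acyl migration in the freed diacylglycerol; both esters and the tetrasubstituted alkene are inert to the reagent.

**Compound list**

1 | (R)-α-ionone, (3E)-4-[(1R)-2,6,6-trimethylcyclohex-2-en-1-yl]but-3-en-2-one | CC(=O)/C=C/[C@@H]1C(C)(C)CCC=C1C | starting material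
2 | triethylsilyl enol ether of 3 (E/Z), triethyl({4-[(1R)-2,6,6-trimethylcyclohex-2-en-1-yl]but-2-en-2-yl}oxy)silane | CC[Si](CC)(CC)OC(C)=CC[C@@H]1C(C)(C)CCC=C1C | intermediate
3 | (R)-dihydro-α-ionone, 4-[(1R)-2,6,6-trimethylcyclohex-2-en-1-yl]butan-2-one | CC(=O)CC[C@@H]1C(C)(C)CCC=C1C | intermediate
4 | (R)-citronellic acid, (3R)-3,7-dimethyloct-6-enoic acid | OC(=O)C[C@H](C)CCC=C(C)C | starting material
5 | ozonide, (3R)-5-(5,5-dimethyl-1,2,4-trioxolan-3-yl)-3-methylpentanoic acid | OC(=O)C[C@H](C)CCC1OOC(C)(C)O1 | intermediate
6 | (3R)-6-hydroxy-3-methylhexanoic acid | OC(=O)C[C@H](C)CCCO | intermediate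
7 | (3R)-6-bromo-3-methylhexanoic acid | OC(=O)C[C@H](C)CCCBr | intermediate
8 | [(4R)-5-carboxy-4-methylpentyl]triphenylphosphonium bromide | OC(=O)C[C@H](C)CCC[P+](c1ccccc1)(c1ccccc1)c1ccccc1.[Br-] | intermediate
9 | potassium (3R)-3-methyl-6-(triphenyl-λ5-phosphanylidene)hexanoate (ylide carboxylate) | [K+].[O-]C(=O)C[C@H](C)CCC=P(c1ccccc1)(c1ccccc1)c1ccccc1 | intermediate
10 | (3R)-3,7-dimethyl-9-[(1R)-2,6,6-trimethylcyclohex-2-en-1-yl]non-6-enoic acid, E/Z mixture at C8=C9 | OC(=O)C[C@H](C)CCC=C(C)CC[C@@H]1C(C)(C)CCC=C1C | intermediate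
11 | C10 carbocation from 10 (ring alkene protonated at C1) | OC(=O)C[C@H](C)CCC=C(C)CC[C@@H]1C(C)(C)CCC[C+]1C | intermediate
12 | C8 carbocation, (5R,10S,13R)-15-carboxylabdan-8-ylium (both C9 epimers) | OC(=O)C[C@H](C)CCC1[C+](C)CC[C@@H]2C(C)(C)CCC[C@@]12C | intermediate
13 | (5R,10R,13R)-labd-7-en-15-oic acid (both C9 epimers) | OC(=O)C[C@H](C)CCC1C(C)=CC[C@@H]2C(C)(C)CCC[C@@]12C | intermediate
14 | (5R,10R,13R)-labd-8(17)-en-15-oic acid (both C9 epimers) | OC(=O)C[C@H](C)CCC1C(=C)CC[C@@H]2C(C)(C)CCC[C@@]12C | intermediate
15 | (5R,10R,13R)-labd-8-en-15-oic acid (ent-labdane ring configuration) | OC(=O)C[C@H](C)CCC1=C(C)CC[C@@H]2C(C)(C)CCC[C@@]12C | intermediate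
16 | (S)-solketal, [(4S)-2,2-dimethyl-1,3-dioxolan-4-yl]methanol | CC1(C)OC[C@H](CO)O1 | starting material
17 | (4R)-4-{[(tert-butyldiphenylsilyl)oxy]methyl}-2,2-dimethyl-1,3-dioxolane | CC1(C)OC[C@H](CO[Si](c2ccccc2)(c2ccccc2)C(C)(C)C)O1 | intermediate
18 | (2R)-3-[(tert-butyldiphenylsilyl)oxy]propane-1,2-diol (3-O-TBDPS-sn-glycerol) | OC[C@H](CO[Si](c1ccccc1)(c1ccccc1)C(C)(C)C)O | intermediate
19 | (2R)-3-[(tert-butyldiphenylsilyl)oxy]-2-hydroxypropyl acetate (1-O-acetyl-3-O-TBDPS-sn-glycerol) | CC(=O)OC[C@H](CO[Si](c1ccccc1)(c1ccccc1)C(C)(C)C)O | intermediate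
20 | (2R)-1-acetoxy-3-[(tert-butyldiphenylsilyl)oxy]propan-2-yl (5R,10R,13R)-labd-8-en-15-oate | CC(=O)OC[C@H](CO[Si](c1ccccc1)(c1ccccc1)C(C)(C)C)OC(=O)C[C@H](C)CCC1=C(C)CC[C@@H]2C(C)(C)CCC[C@@]12C | intermediate
21 | (2S)-1-acetoxy-3-hydroxypropan-2-yl (5R,10R,13R)-labd-8-en-15-oate (1-O-acetyl-2-O-acyl-sn-glycerol, CNP0216082.1) | CC(=O)OC[C@H](CO)OC(=O)C[C@H](C)CCC1=C(C)CC[C@@H]2C(C)(C)CCC[C@@]12C | target

**Step count**

Total: 11 steps. Longest linear sequence: 7 steps (steps 2, 3, 4, 5, 6, 10, 11, from (R)-citronellic acid).

**Steps most likely to fail**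

1. Step 6. Two processes can go wrong. The C10 cation may lose the C5 proton faster than C9 arrives, so the ring alkene drifts to the tetrasubstituted position and the C5/C10 configuration leaks; this would show as a diastereomer, because C13 is fixed. The superacid may also divert material through protonation of the chain alkene. The fallback sets out from 10 and comes back at 15. It replaces the free cation in superacid by a concerted proton transfer from a Lewis-acid-assisted Brønsted acid in a non-ionising solvent, run on the ester. Acid 10 would be methylated (MeI, K2CO3, DMF) to methyl (3R)-3,7-dimethyl-9-[(1R)-2,6,6-trimethylcyclohex-2-en-1-yl]non-6-enoate F1. F1 would be closed with SnCl4·CF3CO2H in CH2Cl2 at −78 °C, a reagent known to complete ring closure of monocyclic polyprenoid intermediates with retention of their ring stereocentre. The crude alkene mixture would be equilibrated with HI in benzene to methyl (5R,10R,13R)-labd-8-en-15-oate F2, and F2 saponified (LiOH, THF–MeOH–H2O) to 15.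

2. Step 11. Once the primary hydroxyl is free, the secondary terpenoid acyl group can migrate to it (1,2- to 1,3-diacylglycerol), and the robust TBDPS ether may cleave slowly enough for this to compete. The fallback sets out from 16 and comes back at 21. It uses an ether that is removed oxidatively at neutral pH instead of a silyl ether. Alcohol 16 would be alkylated (NaH, 4-methoxybenzyl chloride, Bu4NI, THF) to (4S)-4-{[(4-methoxybenzyl)oxy]methyl}-2,2-dimethyl-1,3-dioxolane F3. Acetal hydrolysis (AcOH–H2O) would give (2R)-3-[(4-methoxybenzyl)oxy]propane-1,2-diol F4. Primary acetylation (AcCl, 2,4,6-collidine, −78 °C) would give (2S)-2-hydroxy-3-[(4-methoxybenzyl)oxy]propyl acetate F5. Steglich esterification with 15 would give (2S)-1-acetoxy-3-[(4-methoxybenzyl)oxy]propan-2-yl (5R,10R,13R)-labd-8-en-15-oate F6. DDQ in CH2Cl2–pH 7 buffer at 0 °C would then release 21.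

3. Step 9. Regiocontrol may be lost through over-acetylation to the diacetate, or through acetylation at or migration to the secondary oxygen; the terpenoid acid would then end up on the wrong carbon. The fallback sets out from 18 and comes back at 19. It uses tin-acetal-directed acylation instead of kinetic discrimination by a hindered base. Diol 18 would be heated with Bu2SnO in toluene with removal of water to give the stannylene acetal (4S)-2,2-dibutyl-4-{[(tert-butyldiphenylsilyl)oxy]methyl}-1,3,2-dioxastannolane F7. F7 would be treated with AcCl at 0 °C, which should acylate the primary oxygen to give 19.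

**Further compounds**

F1 | step 6 | methyl (3R)-3,7-dimethyl-9-[(1R)-2,6,6-trimethylcyclohex-2-en-1-yl]non-6-enoate (E/Z) | COC(=O)C[C@H](C)CCC=C(C)CC[C@@H]1C(C)(C)CCC=C1C
F2 | step 6 | methyl (5R,10R,13R)-labd-8-en-15-oate | COC(=O)C[C@H](C)CCC1=C(C)CC[C@@H]2C(C)(C)CCC[C@@]12C
F3 | step 11 | (4S)-4-{[(4-methoxybenzyl)oxy]methyl}-2,2-dimethyl-1,3-dioxolane | CC1(C)OC[C@H](COCc2ccc(OC)cc2)O1
F4 | step 11 | (2R)-3-[(4-methoxybenzyl)oxy]propane-1,2-diol | OC[C@H](COCc1ccc(OC)cc1)O
F5 | step 11 | (2S)-2-hydroxy-3-[(4-methoxybenzyl)oxy]propyl acetate | CC(=O)OC[C@H](COCc1ccc(OC)cc1)O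
F6 | step 11 | (2S)-1-acetoxy-3-[(4-methoxybenzyl)oxy]propan-2-yl (5R,10R,13R)-labd-8-en-15-oate | CC(=O)OC[C@H](COCc1ccc(OC)cc1)OC(=O)C[C@H](C)CCC1=C(C)CC[C@@H]2C(C)(C)CCC[C@@]12C
F7 | step 9 | (4S)-2,2-dibutyl-4-{[(tert-butyldiphenylsilyl)oxy]methyl}-1,3,2-dioxastannolane | CCCC[Sn]1(CCCC)OC[C@H](CO[Si](c2ccccc2)(c2ccccc2)C(C)(C)C)O1
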